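**Plan**

1. Retrosynthesis: the O1–C8a and C6–O bonds are cut last, giving an open (Z)-styrenyl p-methoxyphenol that already carries the C2 tertiary alcohol. The C4–C4a bond is cut next (Sonogashira), leaving an (S)-tertiary propargylic alcohol and 2-iodo-4-methoxyphenol.
2. The alkynol comes from the Sharpless epoxide of an E-allylic alcohol, made by Zr-catalysed carboalumination of an enyne. The enyne comes from methylenation and Eschenmoser–Tanabe fragmentation of an epoxidized Robinson octalone (2,6-dimethylcyclohexanone + methyl vinyl ketone).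
3. Forward order of rings: the cyclohexane is the commercial ketone. A temporary ring B (holding C1', C2', both linker carbons, C2 and C3) is annulated and then unzipped to ketone plus terminal alkyne. The pyran ring is closed last, on an arene that carries no protecting group.
4. Stereochemistry: C1' comes from the asymmetric Michael reaction of the (S)-1-phenylethylamine imine. C3' is set by thermodynamic equilibration in the octalone (8-Me equatorial, trans to the axial 4a-Me). C2 comes from Sharpless epoxidation (L-(+)-DET) and is kept because its C–O bond is never broken.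
5. Enabling feature: in the o-quinone made from the C5 phenol, C8a is the β-carbon of the enone O=C5–C4a=C8a and sits next to the side-chain carbon C4a. The C2 oxygen is held over C8a by the (Z)-C3=C4 bridge, so C6 oxygenation and pyran closure occur in one operation and aromatization gives the 5,6-diol.

Key step: step 15

Remark: the target is read as (2S)-2-{2-[(1R,3R)-1,3-dimethyl-2-methylidenecyclohexyl]ethyl}-8-methoxy-2-methyl-2H-chromene-5,6-diol (methyls on C1' and C3' trans). Compounds 1, 2, 4 and 19 are taken as commercial. Chromene atoms are numbered O1–C8a and carbocycle atoms are primed.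

**Route**

Step 1
Reactants: 1 2,6-dimethylcyclohexan-1-one (cis/trans mixture); 2 (S)-1-phenylethan-1-amine
Product: 3 (1S)-N-(2,6-dimethylcyclohexylidene)-1-phenylethan-1-amine
Conditions: cat. TsOH, toluene, reflux, Dean–Stark
Reagents that add atoms: none
Why: Acid-catalysed ketimine condensation with azeotropic water removal installs the chiral auxiliary; the ring stereocentres are irrelevant at this stage because the imine reacts through its enamine tautomer.

Step 2
Reactants: 3; 4 but-3-en-2-one (methyl vinyl ketone)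
Product: 6 (2R)-2,6-dimethyl-2-(3-oxobutyl)cyclohexan-1-one (C6 epimers), via Michael adduct imine 5 (not isolated)
Conditions: THF, 23 °C, 3 d; then 10% aq. AcOH
Reagents that add atoms: water O
Why: In the asymmetric Michael reaction of chiral imines (aza-ene type), the secondary enamine tautomer adds to the enone on the face anti to the phenyl group with internal N–H transfer, which should set the quaternary C1' as R, as the (S)-amine does in the parent 2-methyl series.

Step 3
Reactants: 6
Product: 8 (4aR,8R)-4a,8-dimethyl-4,4a,5,6,7,8-hexahydronaphthalen-2(3H)-one, via aldol ketol 7 (not isolated)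
Conditions: NaOMe (0.2 equiv), MeOH, 0 °C to reflux
Reagents that add atoms: none
Why: The intramolecular aldol condensation of the Robinson annulation closes ring B, and C8 should equilibrate through the dienolate to the trans isomer (8-Me equatorial, avoiding a 1,3-diaxial contact with the axial 4a-Me), which fixes C3' relative to C1'.

Step 4
Reactants: 8
Product: 9 (4aR,8R)-1,8a-epoxy-4a,8-dimethyloctahydronaphthalen-2(1H)-one (both epoxide faces)
Conditions: 30% H2O2, NaOH (0.3 equiv), MeOH, 0 to 23 °C
Reagents that add atoms: hydrogen peroxide OO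
Why: Weitz–Scheffer nucleophilic epoxidation of the enone; the epoxide configuration is immaterial because both epoxide carbons lose their stereochemistry in step 5, and C8 is no longer epimerizable once the enone is gone.

Step 5
Reactants: 9
Product: 11 (2R,6R)-2-(but-3-yn-1-yl)-2,6-dimethylcyclohexan-1-one, via epoxy tosylhydrazone 10 (not isolated)
Conditions: TsNHNH2, AcOH/CH2Cl2 1:1, −20 to 23 °C
Reagents that add atoms: none
Why: Eschenmoser–Tanabe fragmentation: the hydrazone opens the epoxide to an azoalkene alkoxide that cleaves the C1–C8a bond with loss of N2 and sulfinate, unzipping ring B to the ring ketone and a terminal alkyne without touching C1' or C3'.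

Step 6
Reactants: 11
Product: 12 (1R,3R)-1-(but-3-yn-1-yl)-1,3-dimethyl-2-methylidenecyclohexane
Conditions: Zn, CH2Br2, TiCl4, THF/CH2Cl2, 0 to 23 °C
Reagents that add atoms: dibromomethane BrCBr
Why: Takai–Lombardo methylenation uses a non-basic Zn/Ti gem-dimetallic reagent that converts hindered, enolizable ketones into methylidene compounds without epimerizing the α-CH(Me) centre and tolerates the alkyne.

Step 7
Reactants: 12
Product: 14 (2E)-5-[(1R,3R)-1,3-dimethyl-2-methylidenecyclohexyl]-3-methylpent-2-en-1-ol, via E-alkenylalane 13 (not isolated)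
Conditions: Me3Al (2.5 equiv), Cp2ZrCl2 (0.25 equiv), CH2Cl2, 0 to 23 °C; then n-BuLi, THF, −78 °C; (CH2O)n, to 23 °C
Reagents that add atoms: trimethylaluminium C[Al](C)C; paraformaldehyde (as formaldehyde) C=O
Why: Negishi zirconium-catalysed carboalumination adds Me–Al syn across the terminal alkyne with Al on the terminal carbon, and the derived alanate is hydroxymethylated with retention, giving only the E-trisubstituted allylic alcohol; the hindered 1,1-disubstituted ring alkene should stay inert.

Step 8
Reactants: 14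
Product: 15 [(2S,3S)-3-{2-[(1R,3R)-1,3-dimethyl-2-methylidenecyclohexyl]ethyl}-3-methyloxiran-2-yl]methanol
Conditions: Ti(Oi-Pr)4 (cat.), L-(+)-diethyl tartrate (cat.), t-BuOOH, 4 Å MS, CH2Cl2, −20 °C
Reagents that add atoms: tert-butyl hydroperoxide CC(C)(C)OO
Why: Sharpless asymmetric epoxidation under reagent control; L-(+)-tartrate should deliver oxygen to the face that gives the (2S,3S)-epoxide, as it does with geraniol, so the future C2 centre is fixed by olefin geometry plus catalyst.

Step 9
Reactants: 15
Product: 16 (2R,3S)-2-(chloromethyl)-3-{2-[(1R,3R)-1,3-dimethyl-2-methylidenecyclohexyl]ethyl}-3-methyloxirane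
Conditions: PPh3, CCl4, NaHCO3, reflux
Reagents that add atoms: carbon tetrachloride ClC(Cl)(Cl)Cl
Why: Appel chlorination of the primary alcohol under buffered, neutral conditions leaves the epoxide and both of its stereocentres intact.

Step 10
Reactants: 16
Product: 18 (3S)-5-[(1R,3R)-1,3-dimethyl-2-methylidenecyclohexyl]-3-methylpent-1-yn-3-ol, via chlorovinyl carbinol 17 (not isolated)
Conditions: n-BuLi (3.2 equiv), THF, −78 to −30 °C; aq. NH4Cl
Reagents that add atoms: none
Why: Base-induced fragmentation of a 2,3-epoxy chloride to a propargylic alcohol (α-deprotonation, epoxide opening to the chlorovinyl alkoxide, dehydrochlorination) keeps the tertiary C–O bond, so the S carbinol centre is carried over unchanged.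

Step 11
Reactants: 19 2-iodo-4-methoxyphenol
Product: 20 2-iodo-4-methoxyphenyl acetate
Conditions: Ac2O, pyridine, DMAP (cat.), CH2Cl2, 23 °C
Reagents that add atoms: acetic anhydride CC(=O)OC(C)=O
Why: O-Acetylation masks the phenol so that the ortho-alkynylphenol cannot cyclize to a benzofuran under the Pd/Cu conditions of step 12.

Step 12
Reactants: 18; 20
Product: 21 2-{(3S)-5-[(1R,3R)-1,3-dimethyl-2-methylidenecyclohexyl]-3-hydroxy-3-methylpent-1-yn-1-yl}-4-methoxyphenyl acetate
Conditions: PdCl2(PPh3)2 (3 mol%), CuI (5 mol%), Et3N, THF, 23 °C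
Reagents that add atoms: none
Why: Sonogashira coupling of the terminal alkyne with the aryl iodide forms the C4–C4a bond and tolerates the free tertiary alcohol and the aryl acetate.

Step 13
Reactants: 21
Product: 22 2-{(1Z,3S)-5-[(1R,3R)-1,3-dimethyl-2-methylidenecyclohexyl]-3-hydroxy-3-methylpent-1-en-1-yl}-4-methoxyphenyl acetate
Conditions: H2 (1 atm), Lindlar catalyst, quinoline, EtOAc, 23 °C
Reagents that add atoms: none
Why: Lindlar semi-hydrogenation adds H2 syn to the alkyne to give the Z-alkene needed to bring the C2 oxygen next to C8a, while the hindered 1,1-disubstituted ring alkene should not be reduced.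

Step 14
Reactants: 22
Product: 23 2-{(1Z,3S)-5-[(1R,3R)-1,3-dimethyl-2-methylidenecyclohexyl]-3-hydroxy-3-methylpent-1-en-1-yl}-4-methoxyphenol
Conditions: K2CO3 (0.3 equiv), MeOH, 0 °C; pH 7 buffer; used crude
Reagents that add atoms: none
Why: Base-catalysed transesterification frees the phenol under non-acidic conditions, which avoids ionization of the allylic tertiary alcohol and cyclodehydration through the C5 oxygen.

Step 15
Reactants: 23
Product: 26 (2S)-2-{2-[(1R,3R)-1,3-dimethyl-2-methylidenecyclohexyl]ethyl}-8-methoxy-2-methyl-2H-chromene-5,6-diol, via open o-quinone 24 (not isolated), via chromene-5,6-dione 25 (not isolated)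
Conditions: IBX (2.3 equiv), DMF, 0 to 23 °C, dark, Ar; then aq. Na2S2O4, 0 °C
Reagents that add atoms: 2-iodoxybenzoic acid (IBX) O=C1OI(=O)(O)c2ccccc12
Why: Proposed new method: IBX transfers oxygen to the only free ortho position of phenol 23 (C6, since C4a is substituted) to give the 5-methoxy-o-quinone 24, in which C8a is the β-carbon of the enone O=C5–C4a=C8a; the C2 hydroxyl, held over C8a by the (Z)-C3=C4 bond, adds in a conjugate addition and enolization re-aromatizes the ring to the 5,6-catechol. Excess IBX should take this electron-rich catechol on to the stabilized 4,5-dialkoxy-o-quinone 25, which dithionite returns to 26. The closest known reactions are the IBX ortho-oxygenation of phenols to o-quinones with reductive work-up and the intramolecular hetero-Michael capture of o-quinones and quinones by tethered N- and O-nucleophiles (cyclodopa-type and pyranoquinone closures); a tertiary alcohol has not been used in this way. The pyran ring closes by O1–C8a bond formation in the 6-endo-trig mode, and no new stereocentre is made: C2 keeps the S configuration from step 8 because its C–O bond is never broken. The step needs attack at C8a rather than at C8 (a seven-membered closure) or at the C5 carbonyl (a reversible hemiketal that returns to 24), and it needs neutral, cold, dark conditions so that the allylic C2–O bond does not ionize and 25 does not open by retro-oxa-6π before it is reduced.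

**Compound list**

1 | 2,6-dimethylcyclohexan-1-one | CC1CCCC(C)C1=O | starting material
2 | (S)-1-phenylethan-1-amine | C[C@H](N)c1ccccc1 | starting material
3 | (1S)-N-(2,6-dimethylcyclohexylidene)-1-phenylethan-1-amine | C[C@H](N=C1C(C)CCCC1C)c1ccccc1 | intermediate
4 | but-3-en-2-one | C=CC(C)=O | starting material
5 | 4-[(1R)-1,3-dimethyl-2-{[(1S)-1-phenylethyl]imino}cyclohexyl]butan-2-one | C[C@H](N=C1C(C)CCC[C@]1(C)CCC(C)=O)c1ccccc1 | intermediate
6 | (2R)-2,6-dimethyl-2-(3-oxobutyl)cyclohexan-1-one | O=C1C(C)CCC[C@]1(C)CCC(C)=O | intermediate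
7 | (4aR)-8a-hydroxy-4a,8-dimethyloctahydronaphthalen-2(1H)-one | O=C1CC2(O)C(C)CCC[C@]2(C)CC1 | intermediate
8 | (4aR,8R)-4a,8-dimethyl-4,4a,5,6,7,8-hexahydronaphthalen-2(3H)-one | O=C1C=C2[C@H](C)CCC[C@]2(C)CC1 | intermediate
9 | (4aR,8R)-1,8a-epoxy-4a,8-dimethyloctahydronaphthalen-2(1H)-one | O=C1C2OC23[C@H](C)CCC[C@]3(C)CC1 | intermediate
10 | N-tosylhydrazone of 9 | Cc1ccc(cc1)S(=O)(=O)NN=C1C2OC23[C@H](C)CCC[C@]3(C)CC1 | intermediate
11 | (2R,6R)-2-(but-3-yn-1-yl)-2,6-dimethylcyclohexan-1-one | O=C1[C@H](C)CCC[C@]1(C)CCC#C | intermediate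
12 | (1R,3R)-1-(but-3-yn-1-yl)-1,3-dimethyl-2-methylidenecyclohexane | C=C1[C@H](C)CCC[C@]1(C)CCC#C | intermediate
13 | {(1E)-4-[(1R,3R)-1,3-dimethyl-2-methylidenecyclohexyl]-2-methylbut-1-en-1-yl}dimethylalane | C=C1[C@H](C)CCC[C@]1(C)CC/C(C)=C/[Al](C)C | intermediate
14 | (2E)-5-[(1R,3R)-1,3-dimethyl-2-methylidenecyclohexyl]-3-methylpent-2-en-1-ol | C=C1[C@H](C)CCC[C@]1(C)CC/C(C)=C/CO | intermediate
15 | [(2S,3S)-3-{2-[(1R,3R)-1,3-dimethyl-2-methylidenecyclohexyl]ethyl}-3-methyloxiran-2-yl]methanol | C=C1[C@H](C)CCC[C@]1(C)CC[C@]1(C)O[C@H]1CO | intermediate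
16 | (2R,3S)-2-(chloromethyl)-3-{2-[(1R,3R)-1,3-dimethyl-2-methylidenecyclohexyl]ethyl}-3-methyloxirane | C=C1[C@H](C)CCC[C@]1(C)CC[C@]1(C)O[C@H]1CCl | intermediate
17 | (3S)-1-chloro-5-[(1R,3R)-1,3-dimethyl-2-methylidenecyclohexyl]-3-methylpent-1-en-3-ol | C=C1[C@H](C)CCC[C@]1(C)CC[C@](C)(O)C=CCl | intermediate
18 | (3S)-5-[(1R,3R)-1,3-dimethyl-2-methylidenecyclohexyl]-3-methylpent-1-yn-3-ol | C=C1[C@H](C)CCC[C@]1(C)CC[C@](C)(O)C#C | intermediate
19 | 2-iodo-4-methoxyphenol | Oc1ccc(OC)cc1I | starting material
20 | 2-iodo-4-methoxyphenyl acetate | CC(=O)Oc1ccc(OC)cc1I | intermediate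
21 | 2-{(3S)-5-[(1R,3R)-1,3-dimethyl-2-methylidenecyclohexyl]-3-hydroxy-3-methylpent-1-yn-1-yl}-4-methoxyphenyl acetate | C=C1[C@H](C)CCC[C@]1(C)CC[C@](C)(O)C#Cc1cc(OC)ccc1OC(C)=O | intermediate
22 | 2-{(1Z,3S)-5-[(1R,3R)-1,3-dimethyl-2-methylidenecyclohexyl]-3-hydroxy-3-methylpent-1-en-1-yl}-4-methoxyphenyl acetate | C=C1[C@H](C)CCC[C@]1(C)CC[C@](C)(O)/C=C\c1cc(OC)ccc1OC(C)=O | intermediate
23 | 2-{(1Z,3S)-5-[(1R,3R)-1,3-dimethyl-2-methylidenecyclohexyl]-3-hydroxy-3-methylpent-1-en-1-yl}-4-methoxyphenol | C=C1[C@H](C)CCC[C@]1(C)CC[C@](C)(O)/C=C\c1cc(OC)ccc1O | intermediate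
24 | 3-{(1Z,3S)-5-[(1R,3R)-1,3-dimethyl-2-methylidenecyclohexyl]-3-hydroxy-3-methylpent-1-en-1-yl}-5-methoxycyclohexa-3,5-diene-1,2-dione | C=C1[C@H](C)CCC[C@]1(C)CC[C@](C)(O)/C=C\C1=CC(OC)=CC(=O)C1=O | intermediate
25 | (2S)-2-{2-[(1R,3R)-1,3-dimethyl-2-methylidenecyclohexyl]ethyl}-8-methoxy-2-methyl-2H-chromene-5,6-dione | C=C1[C@H](C)CCC[C@]1(C)CC[C@@]1(C)C=CC2=C(O1)C(OC)=CC(=O)C2=O | intermediate
26 | (2S)-2-{2-[(1R,3R)-1,3-dimethyl-2-methylidenecyclohexyl]ethyl}-8-methoxy-2-methyl-2H-chromene-5,6-diol | C=C1[C@H](C)CCC[C@]1(C)CC[C@@]1(C)C=Cc2c(O)c(O)cc(OC)c2O1 | target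

**Step count**

Total steps: 15. Longest linear sequence: 14 (steps 1–10 and 12–15).

**Steps most likely to fail**

Step 15 (proposed method). The open o-quinone may be drained by hemiketalization at C5 followed by dimerization. The free (Z)-phenol may cyclodehydrate through the C5 oxygen with ionization at C2. The pyrano-o-quinone may lose configuration by ring opening before it is reduced. The fallback sets out from 18 and returns at 26; it closes the O1–C8a bond by palladium-catalysed aryl etherification before the C6 oxygen is introduced. Commercial 3-bromo-4-methoxyphenol is protected (MOMCl, i-Pr2NEt) as 2-bromo-1-methoxy-4-(methoxymethoxy)benzene F1. LDA (THF, −78 °C) should deprotonate F1 between Br and OMOM, and iodine then gives 2-bromo-3-iodo-1-methoxy-4-(methoxymethoxy)benzene F2. Sonogashira coupling of 18 at the C–I bond gives the bromoaryl alkynol F3, and Lindlar reduction gives the (Z)-bromostyrenyl carbinol F4. Intramolecular Buchwald–Hartwig etherification of the tertiary alcohol (Pd(OAc)2, t-BuXPhos, Cs2CO3, toluene, 70 °C) gives the 5-MOM-protected chromene F5 with retention at C2. Mild acid (cat. HCl, MeOH, 40 °C) frees the chromen-5-ol F6. The known IBX ortho-oxygenation with dithionite work-up, which passes through 25, then gives 26.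

Step 6. Slow methylenation of the doubly α-branched ketone may allow Lewis-acid enolization and loss of the trans relationship at C3', or the carbenoid may attack the terminal alkyne. The fallback sets out from 11 and returns at 12 by a Peterson olefination. Me3SiCH2Li/CeCl3 (THF, −78 °C) adds without enolization to give the β-hydroxysilane F7, and KH (THF, 0 °C) eliminates it to 12.

Step 5. Acid may open the tetrasubstituted epoxide before the hydrazone fragments, or the new ketone may epimerize at the α-CH(Me) centre in acetic acid. The fallback sets out from 8 and returns at 12; it replaces fragmentation by oxidative excision of C1 and one-carbon homologation. Ozonolysis with oxidative work-up (O3, CH2Cl2/MeOH, −78 °C; H2O2) gives the keto acid F8. TMSCHN2 gives the keto ester F9, and Takai–Lombardo methylenation gives the methylidene ester F10. DIBAL-H (−78 °C) gives the aldehyde F11, and the Ohira–Bestmann reagent (K2CO3, MeOH) gives 12.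

**Further compounds**

F1 | step 15 | 2-bromo-1-methoxy-4-(methoxymethoxy)benzene | COCOc1ccc(OC)c(Br)c1
F2 | step 15 | 2-bromo-3-iodo-1-methoxy-4-(methoxymethoxy)benzene | COCOc1ccc(OC)c(Br)c1I
F3 | step 15 | (3S)-1-[2-bromo-3-methoxy-6-(methoxymethoxy)phenyl]-5-[(1R,3R)-1,3-dimethyl-2-methylidenecyclohexyl]-3-methylpent-1-yn-3-ol | C=C1[C@H](C)CCC[C@]1(C)CC[C@](C)(O)C#Cc1c(Br)c(OC)ccc1OCOC
F4 | step 15 | (1Z,3S)-1-[2-bromo-3-methoxy-6-(methoxymethoxy)phenyl]-5-[(1R,3R)-1,3-dimethyl-2-methylidenecyclohexyl]-3-methylpent-1-en-3-ol | C=C1[C@H](C)CCC[C@]1(C)CC[C@](C)(O)/C=C\c1c(Br)c(OC)ccc1OCOC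
F5 | step 15 | (2S)-2-{2-[(1R,3R)-1,3-dimethyl-2-methylidenecyclohexyl]ethyl}-8-methoxy-5-(methoxymethoxy)-2-methyl-2H-chromene | C=C1[C@H](C)CCC[C@]1(C)CC[C@@]1(C)C=Cc2c(OCOC)ccc(OC)c2O1
F6 | step 15 | (2S)-2-{2-[(1R,3R)-1,3-dimethyl-2-methylidenecyclohexyl]ethyl}-8-methoxy-2-methyl-2H-chromen-5-ol | C=C1[C@H](C)CCC[C@]1(C)CC[C@@]1(C)C=Cc2c(O)ccc(OC)c2O1
F7 | step 6 | (2R,6R)-2-(but-3-yn-1-yl)-2,6-dimethyl-1-[(trimethylsilyl)methyl]cyclohexan-1-ol | C[Si](C)(C)CC1(O)[C@H](C)CCC[C@]1(C)CCC#C
F8 | step 5 | 3-[(1R,3R)-1,3-dimethyl-2-oxocyclohexyl]propanoic acid | O=C1[C@H](C)CCC[C@]1(C)CCC(=O)O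
F9 | step 5 | methyl 3-[(1R,3R)-1,3-dimethyl-2-oxocyclohexyl]propanoate | O=C1[C@H](C)CCC[C@]1(C)CCC(=O)OC
F10 | step 5 | methyl 3-[(1R,3R)-1,3-dimethyl-2-methylidenecyclohexyl]propanoate | C=C1[C@H](C)CCC[C@]1(C)CCC(=O)OC
F11 | step 5 | 3-[(1R,3R)-1,3-dimethyl-2-methylidenecyclohexyl]propanal | C=C1[C@H](C)CCC[C@]1(C)CCC=O
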